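Retrosynthesis: the 6-OH comes from a 6-OMe and the 8-OMe from an 8-OH. Ring A is then cut at C8–C8a (ring expansion) and at C4a–C5 (carbonyl addition), and ring C at O1–C8a and C2–C3 (hetero-Diels–Alder).
Enabling feature: C5, C6, C7 and C8 of ring A each carry an oxygen and match the four ring carbons of dimethyl squarate one to one. C4a=C8a is the C3=C2 double bond of a 6-aryl-4H-pyran-4-one that still has a hydrogen on the carbon next to the ring oxygen.
Forward: ring B is bought as 2-hydroxy-6-methoxybenzaldehyde, and ring C is made first by cycloaddition, iodination at the future C4a and dehydrogenation. Iodine–magnesium exchange and addition to the squarate join C4a to C5, and ring A closes last by thermal ring expansion.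
End game: methylation of the free 8-OH (the 5-OH is chelated), hydrogenolysis of the 2'-benzyl ether, then chelation-directed cleavage of the 6-methyl ether.
Stereochemistry: the target has no stereocentre. The centres that appear on the way (C2 of the dihydropyranones, the carbinol carbon, C8a of the dienone) are racemic and are all flattened again.

Key step: step 6

Remark: the target SMILES holds no stereocentre and rotation about C2–C1' is taken to be fast at room temperature, so the compound is treated as achiral and no enantioselective step is needed.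

Step 1
Reactants: 1 2-hydroxy-6-methoxybenzaldehyde
Product: 2 2-(benzyloxy)-6-methoxybenzaldehyde
Conditions: BnBr, K2CO3, DMF, rt → 50 °C
Reagents that add atoms: benzyl bromide, BrCc1ccccc1
Why: Williamson ether synthesis on the only phenol; the benzyl ether shields the future 2'-OH from the Grignard reagent, the base and the methylating agent used later and leaves under neutral hydrogenolysis.

Step 2
Reactants: 2 2-(benzyloxy)-6-methoxybenzaldehyde, 3 Danishefsky's diene [(E)-1-methoxy-3-(trimethylsilyloxy)buta-1,3-diene]
Product: 5 rac-2-[2-(benzyloxy)-6-methoxyphenyl]-2,3-dihydro-4H-pyran-4-one, via silyl enol ether cycloadduct 4 (not isolated)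
Conditions: ZnCl2 (20 mol %), THF, rt; then TFA (cat.), CH2Cl2, 0 °C
Reagents that add atoms: none
Why: Lewis-acid-catalysed hetero-Diels–Alder reaction of an aromatic aldehyde with Danishefsky's diene (the ortho ether oxygens help zinc to bind the carbonyl group), followed by acid-induced loss of methanol and of the silyl group; the new C2 centre is racemic and is erased in step 4.

Step 3
Reactants: 5 rac-2-[2-(benzyloxy)-6-methoxyphenyl]-2,3-dihydro-4H-pyran-4-one
Product: 6 rac-2-[2-(benzyloxy)-6-methoxyphenyl]-5-iodo-2,3-dihydro-4H-pyran-4-one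
Conditions: I2, pyridine/CH2Cl2, 0 °C → rt
Reagents that add atoms: iodine, II
Why: Johnson α-iodination of a cyclic enone; at this oxidation level C5 is the only sp2 α-carbon, so iodine marks the future C4a without competition from C3, and the iodine–pyridine complex is too mild to iodinate the dialkoxyarene.

Step 4
Reactants: 6 rac-2-[2-(benzyloxy)-6-methoxyphenyl]-5-iodo-2,3-dihydro-4H-pyran-4-one
Product: 7 2-[2-(benzyloxy)-6-methoxyphenyl]-5-iodo-4H-pyran-4-one
Conditions: DDQ, 1,4-dioxane, 80–100 °C
Reagents that add atoms: none
Why: DDQ dehydrogenation of the flavanone-to-flavone type, in which hydride leaves from C2–H (benzylic to a 2,6-dialkoxyaryl ring and α to oxygen) and loss of a C3 proton gives the pyranone, while the unactivated O-benzyl group and the vinyl iodide should stay untouched.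

Step 5
Reactants: 7 2-[2-(benzyloxy)-6-methoxyphenyl]-5-iodo-4H-pyran-4-one, 8 dimethyl squarate (3,4-dimethoxycyclobut-3-ene-1,2-dione)
Product: 10 rac-4-{6-[2-(benzyloxy)-6-methoxyphenyl]-4-oxo-4H-pyran-3-yl}-4-hydroxy-2,3-dimethoxycyclobut-2-en-1-one, via pyranonylmagnesium chloride 9 (not isolated)
Conditions: iPrMgCl·LiCl, THF, −40 °C; cannulated into 8, THF, −78 → −30 °C; sat. aq NH4Cl, −30 °C
Reagents that add atoms: none
Why: Iodine–magnesium exchange with the turbo-Grignard reagent, established for α-iodo-β-alkoxy-unsaturated carbonyl compounds such as 5-iodo-1,3-dioxin-4-ones and 5-iodouracils, followed by the standard 1,2-addition of an organometal to a squarate carbonyl; 7 has no enolisable hydrogen, magnesium at −40 °C should hold back β-elimination of the ring oxygen, and the racemic carbinol centre disappears in step 6.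

Step 6
Reactants: 10 rac-4-{6-[2-(benzyloxy)-6-methoxyphenyl]-4-oxo-4H-pyran-3-yl}-4-hydroxy-2,3-dimethoxycyclobut-2-en-1-one
Product: 13 2'-benzyloxy-5,8-dihydroxy-6,7,6'-trimethoxyflavone, via dienylketene 11 (not isolated), via cyclohexadienone 12 (not isolated)
Conditions: degassed PhMe (0.02 M), 110 °C, Ar; isolation under Ar
Reagents that add atoms: none
Why: On heating, the C1–C4 bond of the four-membered ring (carbonyl carbon to carbinol carbon) breaks in a conrotatory 4π process to give dienylketene 11; its ketene carbon bonds to the pyranone C2–H carbon (C8–C8a of the flavone) to give dienone 12, and a proton shift from C8a to O8 delivers the aromatic hydroquinone 13. The closest known reaction type is the Moore rearrangement of 4-alkenyl- and 4-heteroaryl-4-hydroxycyclobutenones (electron-poor pyridyl groups included) to hydroquinones, and the pyranon-3-yl group is a cyclic β-alkoxy-enone member of that alkenyl class. Ring A, the only ring formed, closes as a six-membered carbocycle by thermal disrotatory 6π electrocyclisation of the array C8=C7–C6=C5–C4a=C8a. No stereocentre survives, because the carbinol centre of 10 becomes sp2 on ring opening and the C8a centre of 12 is lost on enolisation. Torquoselectivity decides whether closure is possible at all: a hydroxyl donor on the breaking bond rotates outward, so the pyranonyl group ends up cis to the ketene arm, and the O–H···O=C4 hydrogen bond (the later 5-OH chelate) then holds the reactive s-cis rotamer. Regiochemistry is fixed because the other neighbour of the attachment carbon is the carbonyl carbon C4, which leaves the C2–H carbon as the only sp2 terminus within reach.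

Step 7
Reactants: 13 2'-benzyloxy-5,8-dihydroxy-6,7,6'-trimethoxyflavone
Product: 14 2'-benzyloxy-5-hydroxy-6,7,8,6'-tetramethoxyflavone
Conditions: MeI (1.05 equiv), K2CO3, degassed acetone, 40 °C, Ar
Reagents that add atoms: iodomethane, CI
Why: Partial Williamson methylation of a 5,8-dihydroxyflavone, in which the 5-OH is tied up in a hydrogen bond to C4=O and is far less nucleophilic, so one equivalent of iodomethane should go to O8 only.

Step 8
Reactants: 14 2'-benzyloxy-5-hydroxy-6,7,8,6'-tetramethoxyflavone
Product: 15 5,2'-dihydroxy-6,7,8,6'-tetramethoxyflavone (skullcapflavone II)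
Conditions: H2 (1 atm), 10% Pd/C, EtOAc/MeOH, rt
Reagents that add atoms: none
Why: Catalytic hydrogenolysis of an aryl benzyl ether, routine on benzyloxyflavones without reduction of C2=C3, and placed before the Lewis acid step because aluminium bromide would not spare the benzyl ether cleanly.

Step 9
Reactants: 15 5,2'-dihydroxy-6,7,8,6'-tetramethoxyflavone
Product: 16 5,6,2'-trihydroxy-7,8,6'-trimethoxyflavone (target)
Conditions: AlBr3 (ca. 6 equiv), MeCN, 0 °C → rt, monitored; then 2 M HCl
Reagents that add atoms: none
Why: Chelation-directed aryl methyl ether cleavage with an aluminium halide in acetonitrile, the reaction type that converts 5-hydroxy-6,7-dimethoxyflavones into 5,6-dihydroxy-7-methoxyflavones; the 6-methoxy oxygen is the only one that can share aluminium with the 5-phenoxide, so bromide should dealkylate it first, and short time and low temperature guard the 7-, 8- and 6'-methyl ethers.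

Compound list
1 | 2-hydroxy-6-methoxybenzaldehyde | COc1cccc(O)c1C=O | starting material
2 | 2-(benzyloxy)-6-methoxybenzaldehyde | COc1cccc(OCc2ccccc2)c1C=O | intermediate
3 | Danishefsky's diene, (E)-1-methoxy-3-(trimethylsilyloxy)buta-1,3-diene | CO/C=C/C(=C)O[Si](C)(C)C | starting material
4 | 2-[2-(benzyloxy)-6-methoxyphenyl]-6-methoxy-4-(trimethylsilyloxy)-3,6-dihydro-2H-pyran (racemic diastereomer mixture, not isolated) | COC1C=C(O[Si](C)(C)C)CC(O1)c1c(OC)cccc1OCc1ccccc1 | intermediate
5 | rac-2-[2-(benzyloxy)-6-methoxyphenyl]-2,3-dihydro-4H-pyran-4-one | O=C1C=COC(C1)c1c(OC)cccc1OCc1ccccc1 | intermediate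
6 | rac-2-[2-(benzyloxy)-6-methoxyphenyl]-5-iodo-2,3-dihydro-4H-pyran-4-one | O=C1C(I)=COC(C1)c1c(OC)cccc1OCc1ccccc1 | intermediate
7 | 2-[2-(benzyloxy)-6-methoxyphenyl]-5-iodo-4H-pyran-4-one | O=c1c(I)coc(c1)-c1c(OC)cccc1OCc1ccccc1 | intermediate
8 | dimethyl squarate, 3,4-dimethoxycyclobut-3-ene-1,2-dione | COC1=C(OC)C(=O)C1=O | starting material
9 | {6-[2-(benzyloxy)-6-methoxyphenyl]-4-oxo-4H-pyran-3-yl}magnesium chloride (LiCl complex, not isolated) | O=c1c([Mg]Cl)coc(c1)-c1c(OC)cccc1OCc1ccccc1 | intermediate
10 | rac-4-{6-[2-(benzyloxy)-6-methoxyphenyl]-4-oxo-4H-pyran-3-yl}-4-hydroxy-2,3-dimethoxycyclobut-2-en-1-one | O=C1C(OC)=C(OC)C1(O)c1coc(cc1=O)-c1c(OC)cccc1OCc1ccccc1 | intermediate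
11 | (3Z)-4-{6-[2-(benzyloxy)-6-methoxyphenyl]-4-oxo-4H-pyran-3-yl}-4-hydroxy-2,3-dimethoxybuta-1,3-dien-1-one, pyranonyl group cis to the ketene arm (not isolated) | O=C=C(OC)/C(OC)=C(/O)c1coc(cc1=O)-c1c(OC)cccc1OCc1ccccc1 | intermediate
12 | rac-2-[2-(benzyloxy)-6-methoxyphenyl]-5-hydroxy-6,7-dimethoxy-4H-chromene-4,8(8aH)-dione (not isolated) | O=C1C(OC)=C(OC)C(O)=C2C1OC(=CC2=O)c1c(OC)cccc1OCc1ccccc1 | intermediate
13 | 2'-benzyloxy-5,8-dihydroxy-6,7,6'-trimethoxyflavone | COc1cccc(OCc2ccccc2)c1-c1cc(=O)c2c(O)c(OC)c(OC)c(O)c2o1 | intermediate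
14 | 2'-benzyloxy-5-hydroxy-6,7,8,6'-tetramethoxyflavone | COc1cccc(OCc2ccccc2)c1-c1cc(=O)c2c(O)c(OC)c(OC)c(OC)c2o1 | intermediate
15 | 5,2'-dihydroxy-6,7,8,6'-tetramethoxyflavone | COc1cccc(O)c1-c1cc(=O)c2c(O)c(OC)c(OC)c(OC)c2o1 | intermediate
16 | 5,6,2'-trihydroxy-7,8,6'-trimethoxyflavone | COc1cccc(O)c1-c1cc(=O)c2c(O)c(O)c(OC)c(OC)c2o1 | target

Total step count: 9. Longest linear sequence: 9 steps (1 → 16); 3 and 8 are bought and enter directly.

Steps most likely to fail

Step 5.
- **Risk:** The magnesiated pyranone may decompose by anti β-elimination of the ring oxygen. The exchange reagent may add in a conjugate sense to the unsubstituted carbon next to the ring oxygen. The stabilised carbanion may also add to the squarate so slowly that it is only protonated on work-up.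
- **Fallback:** Ring A is bought instead of built, which gives up the squarate construction. The route is left at 2, which is condensed (Claisen–Schmidt, KOH, EtOH) with 2'-hydroxy-3',4',5',6'-tetramethoxyacetophenone F1 to give (E)-3-[2-(benzyloxy)-6-methoxyphenyl]-1-(2-hydroxy-3,4,5,6-tetramethoxyphenyl)prop-2-en-1-one F2. Oxidative cyclisation with catalytic I2 in DMSO at 120 °C should give 2'-benzyloxy-5,6,7,8,6'-pentamethoxyflavone F3. AlCl3 in MeCN at room temperature, mild enough to keep the benzyl ether, removes only the peri 5-methyl group and brings the material back to the route at 14.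

Step 6.
- **Risk:** The ketene may be consumed before it closes, through lactone formation after inward rotation of the hydroxyl group or capture by water or by product phenol. Closure onto the electron-poor pyranone carbon may be slow. The hydroquinone may oxidise in air during isolation.
- **Fallback:** The two phenols are told apart by protection before the ring expansion and not by chelation after it. Starting from 10, TESOTf and 2,6-lutidine (CH2Cl2, −78 °C) give 4-{6-[2-(benzyloxy)-6-methoxyphenyl]-4-oxo-4H-pyran-3-yl}-2,3-dimethoxy-4-(triethylsilyloxy)cyclobut-2-en-1-one F4. It has no free hydroxyl group left to lactonise, and its silyloxy group also rotates outward. Heating in toluene should give 2'-benzyloxy-8-hydroxy-6,7,6'-trimethoxy-5-(triethylsilyloxy)flavone F5, a monoprotected hydroquinone that is much less prone to oxidation. MeI and K2CO3 give 2'-benzyloxy-6,7,8,6'-tetramethoxy-5-(triethylsilyloxy)flavone F6, and dilute HCl in THF removes the silyl group, so the route is rejoined at 14.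

Step 9.
- **Risk:** Dealkylation may run on to the 7-methyl ether once the 6-oxygen carries aluminium. The 8- or 6'-methyl ether may compete. The acidic medium may trigger ring opening and re-closure of the pyranone (Wessely–Moser type isomerisation).
- **Fallback:** Oxidative demethylation replaces the Lewis-acidic one and is carried out while the 2'-oxygen is still benzylated, so that the 5-OH is the only phenol. Starting from 14, IBX (DMF, rt) delivers oxygen to the ortho carbon that bears the methoxy group (oxidative demethylation of a 2-methoxyphenol) and gives 2'-benzyloxy-7,8,6'-trimethoxyflavone-5,6-quinone F7. Aqueous Na2S2O4 reduces it to 2'-benzyloxy-5,6-dihydroxy-7,8,6'-trimethoxyflavone F8. Hydrogenolysis (H2, Pd/C) then rejoins the route at the target 16.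

Further compounds
F1 | step 5 | 2'-hydroxy-3',4',5',6'-tetramethoxyacetophenone (additional building block) | CC(=O)c1c(O)c(OC)c(OC)c(OC)c1OC
F2 | step 5 | (E)-3-[2-(benzyloxy)-6-methoxyphenyl]-1-(2-hydroxy-3,4,5,6-tetramethoxyphenyl)prop-2-en-1-one | COc1cccc(OCc2ccccc2)c1/C=C/C(=O)c1c(O)c(OC)c(OC)c(OC)c1OC
F3 | step 5 | 2'-benzyloxy-5,6,7,8,6'-pentamethoxyflavone | COc1cccc(OCc2ccccc2)c1-c1cc(=O)c2c(OC)c(OC)c(OC)c(OC)c2o1
F4 | step 6 | rac-4-{6-[2-(benzyloxy)-6-methoxyphenyl]-4-oxo-4H-pyran-3-yl}-2,3-dimethoxy-4-(triethylsilyloxy)cyclobut-2-en-1-one | O=C1C(OC)=C(OC)C1(O[Si](CC)(CC)CC)c1coc(cc1=O)-c1c(OC)cccc1OCc1ccccc1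
F5 | step 6 | 2'-benzyloxy-8-hydroxy-6,7,6'-trimethoxy-5-(triethylsilyloxy)flavone | COc1cccc(OCc2ccccc2)c1-c1cc(=O)c2c(O[Si](CC)(CC)CC)c(OC)c(OC)c(O)c2o1
F6 | step 6 | 2'-benzyloxy-6,7,8,6'-tetramethoxy-5-(triethylsilyloxy)flavone | COc1cccc(OCc2ccccc2)c1-c1cc(=O)c2c(O[Si](CC)(CC)CC)c(OC)c(OC)c(OC)c2o1
F7 | step 9 | 2'-benzyloxy-7,8,6'-trimethoxyflavone-5,6-quinone | COc1cccc(OCc2ccccc2)c1C1=CC(=O)C2=C(O1)C(OC)=C(OC)C(=O)C2=O
F8 | step 9 | 2'-benzyloxy-5,6-dihydroxy-7,8,6'-trimethoxyflavone | COc1cccc(OCc2ccccc2)c1-c1cc(=O)c2c(O)c(O)c(OC)c(OC)c2o1
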